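Assumption: the SMILES decodes to the trans-(3R,5S) lactone (O1–C2(=O)–C3(Me)–C4–C5) with both chain alkenes E; that compound is made.

**Retrosynthetic overview**
1. 18 ⇒ 16: the C-3 methyl goes on last by trans-selective enolate methylation.
2. 16 ⇒ 15: the lactone ring (the only ring built) is closed by C–O bond formation, a catalytic asymmetric Baeyer–Villiger oxygen insertion run as a dynamic kinetic resolution, which sets C-5.
3. 15 ⇒ 13 + cyclobutanone 14: Tsuji–Trost allylation at the chain terminus.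
4. 13 ⇒ 10 ⇒ 9 ⇒ 7: one-pot CHO → CH3 with carbonate formation, SeO2 oxidation of the terminal (E)-methyl, chelation-controlled O-demethylation.
5. 7 ⇒ 1 + 2: directed ortho-metalation and copper-mediated geranylation. Ring order: arene (bought), cyclobutanone (bought, attached), γ-lactone (ring expansion).

**Route**

Step 1
Reactants: 1 2,3,4-trimethoxybenzaldehyde; 2 geranyl bromide [(2E)-1-bromo-3,7-dimethylocta-2,6-diene]
Product: 7 6-[(2E)-3,7-dimethylocta-2,6-dien-1-yl]-2,3,4-trimethoxybenzaldehyde, via lithium α-amino alkoxide 3 (not isolated), via ortho-lithiated α-amino alkoxide 4 (not isolated), via arylcopper α-amino alkoxide 5 (not isolated), via geranylated α-amino alkoxide 6 (not isolated)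
Conditions: LiN(Me)CH2CH2NMe2 (from MeNHCH2CH2NMe2 + n-BuLi), THF, −20 °C; n-BuLi (1.5 equiv), −20 °C, 12 h; CuBr·SMe2, −78 °C; 2, −78 → 0 °C; H2O
Reagents that add atoms: none
Why: Comins-type directed ortho-metalation, in which the aldehyde is masked in situ as the α-amino alkoxide whose chelating diamine arm steers n-BuLi to C-6 (the only ortho C–H), and the arylcopper then displaces bromide from 2 at the primary carbon (SN2 allylation) with the E-alkene intact; no stereocentre is formed.

Step 2
Reactants: 7 6-[(2E)-3,7-dimethylocta-2,6-dien-1-yl]-2,3,4-trimethoxybenzaldehyde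
Product: 9 6-[(2E)-3,7-dimethylocta-2,6-dien-1-yl]-2-hydroxy-3,4-dimethoxybenzaldehyde, via iodomagnesium phenoxide 8 (not isolated)
Conditions: MgI2·OEt2 (1.5 equiv), toluene, 70 °C; 1 M HCl
Reagents that add atoms: none
Why: Chelation-controlled ether cleavage, in which MgI2 binds the formyl oxygen and the ortho methoxy group so that iodide demethylates only that ether (SN2 at methyl), leaving the other two methoxy groups and the alkenes untouched.

Step 3
Reactants: 9 6-[(2E)-3,7-dimethylocta-2,6-dien-1-yl]-2-hydroxy-3,4-dimethoxybenzaldehyde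
Product: 10 2-hydroxy-6-[(2E,6E)-8-hydroxy-3,7-dimethylocta-2,6-dien-1-yl]-3,4-dimethoxybenzaldehyde
Conditions: SeO2 (0.3 equiv), t-BuOOH (3 equiv), salicylic acid (0.1 equiv), CH2Cl2, 0 °C → rt
Reagents that add atoms: tert-butyl hydroperoxide CC(C)(C)OO
Why: Sharpless SeO2/t-BuOOH allylic oxidation (ene reaction then [2,3]-sigmatropic shift) attacks the most accessible, terminal trisubstituted alkene at its (E)-methyl group and gives the (E)-allylic alcohol, as in geranyl- and farnesyl-type substrates, while the hydrogen-bonded salicylaldehyde is inert.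

Step 4
Reactants: 10 2-hydroxy-6-[(2E,6E)-8-hydroxy-3,7-dimethylocta-2,6-dien-1-yl]-3,4-dimethoxybenzaldehyde
Product: 13 ethyl (2E,6E)-8-(3-hydroxy-4,5-dimethoxy-2-methylphenyl)-2,6-dimethylocta-2,6-dien-1-yl carbonate, via bis(ethyl carbonate) aldehyde 11 (not isolated), via ortho-quinone methide 12 (not isolated)
Conditions: ClCO2Et (2.5 equiv), Et3N, DMAP (cat.), THF, 0 °C; then NaBH4, H2O, 0 °C → rt
Reagents that add atoms: ethyl chloroformate CCOC(=O)Cl
Why: Minami-type one-pot deoxygenation of a salicylaldehyde, in which both hydroxyls are acylated, NaBH4 reduces the aldehyde, the aryl carbonate shifts to the benzylic alkoxide and is expelled to give an ortho-quinone methide that hydride reduces to the ortho-cresol, while the allylic ethyl carbonate is inert to NaBH4 and is kept as the leaving group for step 5.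

Step 5
Reactants: 13 ethyl (2E,6E)-8-(3-hydroxy-4,5-dimethoxy-2-methylphenyl)-2,6-dimethylocta-2,6-dien-1-yl carbonate; 14 cyclobutanone
Product: 15 rac-2-[(2E,6E)-8-(3-hydroxy-4,5-dimethoxy-2-methylphenyl)-2,6-dimethylocta-2,6-dien-1-yl]cyclobutan-1-one
Conditions: Pd(PPh3)4 (5 mol %), pyrrolidine (30 mol %), 14 (5 equiv), DMSO, 25 °C
Reagents that add atoms: none
Why: Tsuji–Trost allylation with enamine co-catalysis, in which zerovalent palladium ionises the allylic carbonate, the pyrrolidine enamine of 14 attacks the unsubstituted allyl terminus so the E-alkene is kept, any phenol O-allylation is reversible under the catalyst, and the new stereocentre is formed racemic.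

Step 6
Reactants: 15 rac-2-[(2E,6E)-8-(3-hydroxy-4,5-dimethoxy-2-methylphenyl)-2,6-dimethylocta-2,6-dien-1-yl]cyclobutan-1-one
Product: 16 (5S)-5-[(2E,6E)-8-(3-hydroxy-4,5-dimethoxy-2-methylphenyl)-2,6-dimethylocta-2,6-dien-1-yl]oxolan-2-one
Conditions: 9-amino-9-deoxy-epi-quinidine or 9-amino-9-deoxy-epi-quinine (10 mol %), TRIP [3,3′-bis(2,4,6-triisopropylphenyl)-1,1′-binaphthyl-2,2′-diyl hydrogen phosphate] (20 mol %; its enantiomer and the amine chosen together for the (5S) product), 50% aq. H2O2 (1.3 equiv, added over 12 h), 1,4-dioxane, 30 °C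
Reagents that add atoms: hydrogen peroxide OO
Why: Proposed new method: a Baeyer–Villiger oxygen insertion run as a dynamic kinetic resolution under primary-amine/chiral-phosphoric-acid catalysis, in which the amine salt condenses reversibly with the strained ketone, iminium–enamine tautomerism racemises C-2 faster than the slowly dosed H2O2 is consumed, H2O2 adds to the iminium inside the chiral ion pair, and the peroxy adduct of one enantiomer undergoes a strain-driven Criegee 1,2-shift of the more substituted carbon with retention, forming the C5–O bond and the lactone ring in the (S) series; the closest known reaction types are the chiral phosphoric acid/aqueous H2O2 Baeyer–Villiger desymmetrisation of 3-substituted cyclobutanones and primary-amine-salt catalysed oxidations of enones with H2O2, conditions that leave isolated alkenes and phenols alone.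

Step 7
Reactants: 16 (5S)-5-[(2E,6E)-8-(3-hydroxy-4,5-dimethoxy-2-methylphenyl)-2,6-dimethylocta-2,6-dien-1-yl]oxolan-2-one
Product: 18 Antroquinonol Y [(3R,5S)-5-[(2E,6E)-8-(3-hydroxy-4,5-dimethoxy-2-methylphenyl)-2,6-dimethylocta-2,6-dien-1-yl]-3-methyloxolan-2-one], via dilithium phenoxide enolate 17 (not isolated)
Conditions: LiN(i-Pr)2 (2.2 equiv), THF, −78 °C; MeI (1.1 equiv), −78 °C; AcOH
Reagents that add atoms: iodomethane CI
Why: Kinetic alkylation of the lithium lactone enolate (the first equivalent of base only deprotonates the phenol, whose lithium salt is inert to MeI at −78 °C), in which MeI approaches anti to the C-5 side chain (1,3-induction) to give the trans-3,5-disubstituted lactone and thus (3R).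

**Compound list**
1 | 2,3,4-trimethoxybenzaldehyde | COc1ccc(C=O)c(OC)c1OC | starting material
2 | geranyl bromide, (2E)-1-bromo-3,7-dimethylocta-2,6-diene | BrC/C=C(\C)CCC=C(C)C | starting material
3 | lithium α-amino alkoxide (adduct of 1 with LiN(Me)CH2CH2NMe2) | [Li+].[O-]C(N(C)CCN(C)C)c1ccc(OC)c(OC)c1OC | intermediate (not isolated)
4 | ortho-lithiated α-amino alkoxide (C-6 lithio derivative of 3) | [Li+].[O-]C(N(C)CCN(C)C)c1c([Li])cc(OC)c(OC)c1OC | intermediate (not isolated)
5 | arylcopper α-amino alkoxide (C-6 copper derivative of 3) | [Li+].[O-]C(N(C)CCN(C)C)c1c([Cu])cc(OC)c(OC)c1OC | intermediate (not isolated)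
6 | geranylated α-amino alkoxide (C-6 geranyl derivative of 3) | [Li+].[O-]C(N(C)CCN(C)C)c1c(C/C=C(\C)CCC=C(C)C)cc(OC)c(OC)c1OC | intermediate (not isolated)
7 | 6-[(2E)-3,7-dimethylocta-2,6-dien-1-yl]-2,3,4-trimethoxybenzaldehyde | COc1cc(C/C=C(\C)CCC=C(C)C)c(C=O)c(OC)c1OC | intermediate
8 | iodomagnesium phenoxide of 9 | COc1cc(C/C=C(\C)CCC=C(C)C)c(C=O)c(O[Mg]I)c1OC | intermediate (not isolated)
9 | 6-[(2E)-3,7-dimethylocta-2,6-dien-1-yl]-2-hydroxy-3,4-dimethoxybenzaldehyde | COc1cc(C/C=C(\C)CCC=C(C)C)c(C=O)c(O)c1OC | intermediate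
10 | 2-hydroxy-6-[(2E,6E)-8-hydroxy-3,7-dimethylocta-2,6-dien-1-yl]-3,4-dimethoxybenzaldehyde | COc1cc(C/C=C(\C)CC/C=C(\C)CO)c(C=O)c(O)c1OC | intermediate
11 | 2-(ethoxycarbonyloxy)-6-[(2E,6E)-8-(ethoxycarbonyloxy)-3,7-dimethylocta-2,6-dien-1-yl]-3,4-dimethoxybenzaldehyde | COc1cc(C/C=C(\C)CC/C=C(\C)COC(=O)OCC)c(C=O)c(OC(=O)OCC)c1OC | intermediate (not isolated)
12 | 5-[(2E,6E)-8-(ethoxycarbonyloxy)-3,7-dimethylocta-2,6-dien-1-yl]-2,3-dimethoxy-6-methylidenecyclohexa-2,4-dien-1-one (ortho-quinone methide) | C=C1C(=O)C(OC)=C(OC)C=C1C/C=C(\C)CC/C=C(\C)COC(=O)OCC | intermediate (not isolated)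
13 | ethyl (2E,6E)-8-(3-hydroxy-4,5-dimethoxy-2-methylphenyl)-2,6-dimethylocta-2,6-dien-1-yl carbonate | COc1cc(C/C=C(\C)CC/C=C(\C)COC(=O)OCC)c(C)c(O)c1OC | intermediate
14 | cyclobutanone | O=C1CCC1 | starting material
15 | rac-2-[(2E,6E)-8-(3-hydroxy-4,5-dimethoxy-2-methylphenyl)-2,6-dimethylocta-2,6-dien-1-yl]cyclobutan-1-one | COc1cc(C/C=C(\C)CC/C=C(\C)CC2CCC2=O)c(C)c(O)c1OC | intermediate
16 | (5S)-5-[(2E,6E)-8-(3-hydroxy-4,5-dimethoxy-2-methylphenyl)-2,6-dimethylocta-2,6-dien-1-yl]oxolan-2-one | COc1cc(C/C=C(\C)CC/C=C(\C)C[C@@H]2CCC(=O)O2)c(C)c(O)c1OC | intermediate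
17 | dilithium phenoxide enolate of 16 | [Li+].[Li+].COc1cc(C/C=C(\C)CC/C=C(\C)C[C@@H]2CC=C([O-])O2)c(C)c([O-])c1OC | intermediate (not isolated)
18 | Antroquinonol Y, (3R,5S)-5-[(2E,6E)-8-(3-hydroxy-4,5-dimethoxy-2-methylphenyl)-2,6-dimethylocta-2,6-dien-1-yl]-3-methyloxolan-2-one | COc1cc(C/C=C(\C)CC/C=C(\C)C[C@@H]2C[C@@H](C)C(=O)O2)c(C)c(O)c1OC | target

**Step count and risks**
Total steps: 7. Longest linear sequence: 7 (1 → 18); 2 and 14 are bought.

The three steps most likely to fail are steps 1, 5 and 6.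

Step 1 can suffer from incomplete or misdirected lithiation, and surplus n-BuLi ends up as butylcopper that also consumes 2 (a slight excess of 2 is used). The fallback sets out from 2 and, in place of 1, commercial 5-bromo-1,2,3-trimethoxybenzene (COc1cc(Br)cc(OC)c1OC). Bromine–lithium exchange (n-BuLi, THF, −78 °C), CuBr·SMe2 and then 2 give the symmetric arene 5-[(2E)-3,7-dimethylocta-2,6-dien-1-yl]-1,2,3-trimethoxybenzene F1. Vilsmeier–Haack formylation (POCl3, DMF, 60 °C; aq. NaOAc) at either of its two equivalent free positions comes back to the route at 7.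

Step 5 is uncertain because enamine-mediated allylation has not been run on cyclobutanone with a 2-methyl-substituted allyl unit beside a free phenol; self-aldol of 14 and double allylation are the likely losses. The fallback sets out from 13 and replaces the palladium chemistry by an SN2 aza-enolate alkylation. Methanolysis (K2CO3, MeOH) gives (2E,6E)-8-(3-hydroxy-4,5-dimethoxy-2-methylphenyl)-2,6-dimethylocta-2,6-dien-1-ol F2. CBr4/PPh3 (CH2Cl2, 0 °C) gives 5-[(2E,6E)-8-bromo-3,7-dimethylocta-2,6-dien-1-yl]-2,3-dimethoxy-6-methylphenol F3. Cyclobutanone N,N-dimethylhydrazone F4 (from 14 and Me2NNH2) is lithiated with LiN(i-Pr)2 (2.2 equiv of aza-enolate, THF, −78 °C; the first equivalent deprotonates the phenol) and alkylated with F3 to the N,N-dimethylhydrazone of 15 F5. Aqueous oxalic acid then comes back at 15.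

Step 6 is the proposed new step. Racemisation may not outpace oxidation, which would leave a simple kinetic resolution (at most 50%), and the sense and level of induction are unknown; the pairing of amine pseudo-enantiomer and TRIP enantiomer that leads to 16 is assigned by test reactions. The fallback uses known chemistry and moves the stereocontrol to an auxiliary-directed C–C bond formation, so that the C–O bond formation only has to be stereoretentive. It sets out from 13 and goes through bromide F3 as above. Cyclobutanone SAMP-hydrazone F6 (from 14 and (S)-1-amino-2-(methoxymethyl)pyrrolidine) is lithiated with LiN(i-Pr)2 and alkylated with F3 (Enders alkylation) to the (2S)-configured SAMP-hydrazone F7; the antipodal RAMP auxiliary is used if the sense proves opposite. Aqueous oxalic acid releases (2S)-2-[(2E,6E)-8-(3-hydroxy-4,5-dimethoxy-2-methylphenyl)-2,6-dimethylocta-2,6-dien-1-yl]cyclobutan-1-one F8. A classical Baeyer–Villiger oxidation with H2O2 in AcOH/THF at 0 °C, with retention at the migrating carbon, comes back at 16.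

Further compounds
F1 | step 1 | 5-[(2E)-3,7-dimethylocta-2,6-dien-1-yl]-1,2,3-trimethoxybenzene | COc1cc(C/C=C(\C)CCC=C(C)C)cc(OC)c1OC
F2 | step 5 | (2E,6E)-8-(3-hydroxy-4,5-dimethoxy-2-methylphenyl)-2,6-dimethylocta-2,6-dien-1-ol | COc1cc(C/C=C(\C)CC/C=C(\C)CO)c(C)c(O)c1OC
F3 | step 5 | 5-[(2E,6E)-8-bromo-3,7-dimethylocta-2,6-dien-1-yl]-2,3-dimethoxy-6-methylphenol | COc1cc(C/C=C(\C)CC/C=C(\C)CBr)c(C)c(O)c1OC
F4 | step 5 | cyclobutanone N,N-dimethylhydrazone | CN(C)N=C1CCC1
F5 | step 5 | 2-[(2E,6E)-8-(3-hydroxy-4,5-dimethoxy-2-methylphenyl)-2,6-dimethylocta-2,6-dien-1-yl]cyclobutan-1-one N,N-dimethylhydrazone | COc1cc(C/C=C(\C)CC/C=C(\C)CC2CCC2=NN(C)C)c(C)c(O)c1OC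
F6 | step 6 | cyclobutanone SAMP-hydrazone, (2S)-N-cyclobutylidene-2-(methoxymethyl)pyrrolidin-1-amine | COC[C@@H]1CCCN1N=C2CCC2
F7 | step 6 | (2S)-2-[(2E,6E)-8-(3-hydroxy-4,5-dimethoxy-2-methylphenyl)-2,6-dimethylocta-2,6-dien-1-yl]cyclobutan-1-one SAMP-hydrazone | COc1cc(C/C=C(\C)CC/C=C(\C)C[C@@H]2CCC2=NN3CCC[C@H]3COC)c(C)c(O)c1OC
F8 | step 6 | (2S)-2-[(2E,6E)-8-(3-hydroxy-4,5-dimethoxy-2-methylphenyl)-2,6-dimethylocta-2,6-dien-1-yl]cyclobutan-1-one | COc1cc(C/C=C(\C)CC/C=C(\C)C[C@@H]2CCC2=O)c(C)c(O)c1OC
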